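## Retrosynthetic overview

1. The C40 target is cut at C11=C12 and C11'=C12' into the C10 trienedial and two C15 Wittig salts: end A (5S,6S, ring OH trans to the chain) is joined first, end B (5R,6S, ring OH cis) second.
2. Both C15 salts come from one C15 enone carbinol. End A is made by substrate-controlled conjugate borylation/oxidation at C5, end B by catalyst-controlled epoxidation followed by SmI2 opening.
3. The C15 enone carbinol comes from (S)-3-oxo-α-ionone (vinyl addition at C9), which comes from (S)-α-ionone (allylic oxidation at C3).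
4. Rings: both six-membered rings are made first, in one operation, by an enantioselective proton-initiated cation–olefin cyclisation of acyclic pseudoionone (C1–C6 bond, the ring closure that lycopene cyclase performs). This fixes C6, and the batch is divided after step 3.
5. Positions are given in carotenoid numbering (C1 = CMe2, C3 = ring carbonyl, C5 = carbinol carbon, C6 = ring CH, C9 = chain carbon bearing methyl).

Assumption: the antipodes of the two chiral catalysts named in steps 1 and 6 are taken to be the ones that give the configurations drawn; if the sense of induction is the opposite, the mirror-image (step 1) or pseudoenantiomeric (step 6) catalyst is used, and the 3E,5E isomer of pseudoionone is bought or enriched from the technical mixture.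

## Route

Step 1
Reactants: 1 (3E,5E)-pseudoionone
Product: 2 (S)-α-ionone
Conditions: (S,S)-imidodiphosphorimidate acid HN[P(=NSO2CF3)(O2R*)]2, R*O2 = (S)-3,3'-bis[3,5-bis(trifluoromethyl)phenyl]-1,1'-binaphthalene-2,2'-diolate (3 mol%), (CF3)2CHOH, −20 °C
Reagents that add atoms: none
Why: Proposed new method: the confined chiral acid protonates the terminal isopropylidene alkene at C2 while its anion holds the chair-folded chain, so C6 of the C5=C6 alkene attacks the incipient C1 cation on one enantiotopic face (this sets C6 as S) and the C5 cation then loses H-4 to give the α isomer; the closest known reactions are the H3PO4 cyclisation of pseudoionone to racemic α-ionone and the imidodiphosphorimidate-catalysed asymmetric polyene cyclisation of homofarnesol-type substrates in fluorinated alcohols (biomimetic cation–olefin cyclisation).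

Step 2
Reactants: 2 (S)-α-ionone
Product: 3 (S)-3-oxo-α-ionone
Conditions: Rh2(cap)4 (dirhodium tetrakis(caprolactamate), 1 mol%), t-BuOOH (70% in water, 5 equiv), 1,2-dichloroethane, 40 °C
Reagents that add atoms: tert-butyl hydroperoxide, CC(C)(C)OO
Why: Radical allylic oxidation (tert-butylperoxyl chain) at C3, the only allylic ring CH2, gives the ring enone; C6 is not involved and keeps its configuration.

Step 3
Reactants: 3 (S)-3-oxo-α-ionone
Product: 4 C15 enone carbinol (4S)-4-[(1E)-3-hydroxy-3-methylpenta-1,4-dien-1-yl]-3,5,5-trimethylcyclohex-2-en-1-one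
Conditions: CH2=CHMgBr (1.05 equiv, inverse addition), THF, −78 °C; then H2O (pH 7 buffer)
Reagents that add atoms: vinylmagnesium bromide, C=C[Mg]Br
Why: Grignard 1,2-addition goes to the open side-chain methyl ketone in preference to the ring carbonyl, which is shielded by the axial C1 methyl group (the same order is known for borohydride reduction of such enediones); the new carbinol centre is not controlled because it is lost in steps 5 and 8.

Step 4
Reactants: 4 C15 enone carbinol
Product: 6 end-A hydroxy ketone (3S,4S)-3-hydroxy-4-[(1E)-3-hydroxy-3-methylpenta-1,4-dien-1-yl]-3,5,5-trimethylcyclohexan-1-one, via tertiary pinacol boronate 5 (not isolated)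
Conditions: CuCl (5 mol%), DPEphos (5 mol%), NaOt-Bu (10 mol%), B2pin2 (1.2 equiv), MeOH (2 equiv), THF, rt; then NaBO3·4H2O, THF/H2O, rt
Reagents that add atoms: bis(pinacolato)diboron, CC1(C)OB(OC1(C)C)B1OC(C)(C)C(C)(C)O1 (boron group of 5 only); sodium perborate, [Na+].[Na+].O[B-]1(O)OO[B-](O)(O)OO1 (the new oxygen of 6)
Why: Copper-catalysed conjugate borylation of the β,β-disubstituted enone followed by stereoretentive C–B oxidation is a formal enone hydration; the boryl group adds to C5 anti to the C6 side chain, which gives the 5S alcohol trans to the chain.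

Step 5
Reactants: 6 end-A hydroxy ketone
Product: 7 end-A phosphonium bromide [(2E,4E)-5-[(1S,2S)-2-hydroxy-2,6,6-trimethyl-4-oxocyclohexyl]-3-methylpenta-2,4-dien-1-yl]triphenylphosphonium bromide
Conditions: PPh3·HBr (1.0 equiv), MeOH, 0 °C to rt; crystallise the 2E,4E salt
Reagents that add atoms: triphenylphosphine hydrobromide, Br.c1ccc(cc1)P(c1ccccc1)c1ccccc1
Why: Ionisation of the tertiary bis-allylic alcohol and capture of the pentadienyl cation by PPh3 at the terminal carbon (Isler-type C15 Wittig salt formation, SN1 with allylic shift) gives the salt, while the ring aldol unit is not allylic and stays intact.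

Step 6
Reactants: 4 C15 enone carbinol
Product: 8 cis-epoxy ketone (1S,5S,6S)-5-[(1E)-3-hydroxy-3-methylpenta-1,4-dien-1-yl]-4,4,6-trimethyl-7-oxabicyclo[4.1.0]heptan-2-one
Conditions: 9-amino-9-deoxy-epi-quinine bis(trifluoroacetate) (10 mol%), 50% aq. H2O2 (1.5 equiv), 1,4-dioxane, 30 °C
Reagents that add atoms: hydrogen peroxide, OO
Why: Amine-catalysed asymmetric nucleophilic epoxidation (iminium activation of the ring ketone, Weitz–Scheffer type) lets the chiral ammonium salt deliver H2O2 to the C5 face syn to the side chain, against the substrate bias, and ring closure then gives the epoxide cis to the chain; only the enone reacts.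

Step 7
Reactants: 8 cis-epoxy ketone
Product: 9 end-B hydroxy ketone (3R,4S)-3-hydroxy-4-[(1E)-3-hydroxy-3-methylpenta-1,4-dien-1-yl]-3,5,5-trimethylcyclohexan-1-one
Conditions: SmI2 (2.2 equiv), THF/MeOH, −90 °C
Reagents that add atoms: none
Why: Reductive opening of the α,β-epoxy ketone by single-electron transfer (ketyl, then C4–O cleavage) leaves the C5–O bond untouched, so the 5R aldol cis to the chain is obtained.

Step 8
Reactants: 9 end-B hydroxy ketone
Product: 10 end-B phosphonium bromide [(2E,4E)-5-[(1S,2R)-2-hydroxy-2,6,6-trimethyl-4-oxocyclohexyl]-3-methylpenta-2,4-dien-1-yl]triphenylphosphonium bromide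
Conditions: PPh3·HBr (1.0 equiv), MeOH, 0 °C to rt; crystallise the 2E,4E salt
Reagents that add atoms: triphenylphosphine hydrobromide, Br.c1ccc(cc1)P(c1ccccc1)c1ccccc1
Why: Same Isler-type salt formation as in step 5 (allylic cation captured by PPh3), with no stereocentre of the ring involved.

Step 9
Reactants: 7 end-A phosphonium bromide; 11 (2E,4E,6E)-2,7-dimethylocta-2,4,6-trienedial
Product: 13 C25 aldehyde (2E,4E,6E,8E,10E,12E)-13-[(1S,2S)-2-hydroxy-2,6,6-trimethyl-4-oxocyclohexyl]-2,7,11-trimethyltrideca-2,4,6,8,10,12-hexaenal, via phosphorus ylide 12 (not isolated)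
Conditions: 11 (3 equiv), 1,2-epoxybutane/EtOH, reflux; excess 11 recovered
Reagents that add atoms: none
Why: Wittig olefination under neutral conditions (bromide opens the epoxide to an alkoxide that forms the ylide) spares the base-labile aldol unit, the excess dialdehyde ensures mono-olefination, and the new double bond ends up E after equilibration at reflux.

Step 10
Reactants: 13 C25 aldehyde; 10 end-B phosphonium bromide
Product: 15 target (5S,6S,5'R,6'S)-5,5'-dihydroxy-5,6,5',6'-tetrahydro-β,β-carotene-3,3'-dione, via phosphorus ylide 14 (not isolated)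
Conditions: 10 (1.3 equiv), 1,2-epoxybutane/EtOH, reflux; crystallise
Reagents that add atoms: none
Why: A second Wittig olefination under the same neutral conditions joins end B without touching any stereocentre, and the all-E polyene is the thermodynamic isomer reached on heating.

## Compound list

1 | (3E,5E)-pseudoionone, (3E,5E)-6,10-dimethylundeca-3,5,9-trien-2-one | CC(=O)/C=C/C=C(\C)CCC=C(C)C | starting material
2 | (S)-α-ionone, (3E)-4-[(1S)-2,6,6-trimethylcyclohex-2-en-1-yl]but-3-en-2-one | CC(=O)/C=C/[C@H]1C(C)(C)CCC=C1C | intermediate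
3 | (S)-3-oxo-α-ionone, (4S)-3,5,5-trimethyl-4-[(1E)-3-oxobut-1-en-1-yl]cyclohex-2-en-1-one | CC(=O)/C=C/[C@H]1C(C)(C)CC(=O)C=C1C | intermediate
4 | C15 enone carbinol, (4S)-4-[(1E)-3-hydroxy-3-methylpenta-1,4-dien-1-yl]-3,5,5-trimethylcyclohex-2-en-1-one (both epimers at the side-chain carbinol carbon) | C=CC(C)(O)/C=C/[C@H]1C(C)(C)CC(=O)C=C1C | intermediate
5 | tertiary pinacol boronate, the analogue of 6 with a 4,4,5,5-tetramethyl-1,3,2-dioxaborolan-2-yl group in place of the ring OH, boron trans to the side chain | C=CC(C)(O)/C=C/[C@H]1C(C)(C)CC(=O)C[C@]1(C)B2OC(C)(C)C(C)(C)O2 | intermediate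
6 | end-A hydroxy ketone, (3S,4S)-3-hydroxy-4-[(1E)-3-hydroxy-3-methylpenta-1,4-dien-1-yl]-3,5,5-trimethylcyclohexan-1-one (ring OH trans to side chain) | C=CC(C)(O)/C=C/[C@H]1C(C)(C)CC(=O)C[C@]1(C)O | intermediate
7 | end-A phosphonium bromide, [(2E,4E)-5-[(1S,2S)-2-hydroxy-2,6,6-trimethyl-4-oxocyclohexyl]-3-methylpenta-2,4-dien-1-yl]triphenylphosphonium bromide | c1ccccc1[P+](c1ccccc1)(c1ccccc1)C/C=C(C)/C=C/[C@H]1C(C)(C)CC(=O)C[C@]1(C)O.[Br-] | intermediate
8 | cis-epoxy ketone, (1S,5S,6S)-5-[(1E)-3-hydroxy-3-methylpenta-1,4-dien-1-yl]-4,4,6-trimethyl-7-oxabicyclo[4.1.0]heptan-2-one (epoxide oxygen cis to side chain) | C=CC(C)(O)/C=C/[C@H]1C(C)(C)CC(=O)[C@@H]2[C@@]1(C)O2 | intermediate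
9 | end-B hydroxy ketone, (3R,4S)-3-hydroxy-4-[(1E)-3-hydroxy-3-methylpenta-1,4-dien-1-yl]-3,5,5-trimethylcyclohexan-1-one (ring OH cis to side chain) | C=CC(C)(O)/C=C/[C@H]1C(C)(C)CC(=O)C[C@@]1(C)O | intermediate
10 | end-B phosphonium bromide, [(2E,4E)-5-[(1S,2R)-2-hydroxy-2,6,6-trimethyl-4-oxocyclohexyl]-3-methylpenta-2,4-dien-1-yl]triphenylphosphonium bromide | c1ccccc1[P+](c1ccccc1)(c1ccccc1)C/C=C(C)/C=C/[C@H]1C(C)(C)CC(=O)C[C@@]1(C)O.[Br-] | intermediate
11 | (2E,4E,6E)-2,7-dimethylocta-2,4,6-trienedial | O=C/C(C)=C/C=C/C=C(C)/C=O | starting material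
12 | phosphorus ylide of 7 | c1ccccc1P(c1ccccc1)(c1ccccc1)=C/C=C(C)/C=C/[C@H]1C(C)(C)CC(=O)C[C@]1(C)O | intermediate
13 | C25 aldehyde, (2E,4E,6E,8E,10E,12E)-13-[(1S,2S)-2-hydroxy-2,6,6-trimethyl-4-oxocyclohexyl]-2,7,11-trimethyltrideca-2,4,6,8,10,12-hexaenal | CC(/C=C/C=C(C)/C=C/[C@H]1C(C)(C)CC(=O)C[C@]1(C)O)=C\C=C\C=C(C)\C=O | intermediate
14 | phosphorus ylide of 10 | c1ccccc1P(c1ccccc1)(c1ccccc1)=C/C=C(C)/C=C/[C@H]1C(C)(C)CC(=O)C[C@@]1(C)O | intermediate
15 | (5S,6S,5'R,6'S)-5,5'-dihydroxy-5,6,5',6'-tetrahydro-β,β-carotene-3,3'-dione, all-E | CC(/C=C/C=C(C)/C=C/[C@H]1C(C)(C)CC(=O)C[C@]1(C)O)=C\C=C\C=C(C)\C=C\C=C(C)\C=C\[C@H]1C(C)(C)CC(=O)C[C@@]1(C)O | target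

## Step count and risks

Total steps: 10. Longest linear sequence: 7 steps (steps 1, 2, 3, 6, 7, 8, 10; the end-A branch through steps 4, 5 and 9 is equally long).

Steps most likely to fail:

- **Step 1 (asymmetric cyclisation).** The dienone may bind the acid, the enantioselectivity may be low, or α/β/γ double-bond isomers may form. The fallback sets out from 1 and comes back at 2: pseudoionone is cyclised with 85% H3PO4 at 30 °C to racemic α-ionone F1, and the enantiomers are separated by preparative supercritical-fluid chromatography on a chiral stationary phase; the levorotatory S enantiomer is 2.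

- **Step 3 (choice between the two enone carbonyls).** The ring carbonyl may compete for the Grignard reagent. The fallback sets out from 2 and comes back at 4, with the order of events reversed. Vinylmagnesium bromide is added to 2, which has only one carbonyl group, to give (S)-vinyl-α-ionol F2. Ring C3 is then oxidised with Rh2(cap)4 and t-BuOOH, a chromium-free oxidant that does not transpose the tertiary allylic alcohol, to give 4.

- **Step 6 (epoxidation against the substrate bias).** The catalyst may not override the preference for attack anti to the side chain. The fallback sets out from 4 and comes back at 8, and uses a ring hydroxyl as the directing group instead of catalyst control.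
  - Luche reduction of 4 (NaBH4, CeCl3·7H2O, MeOH, −78 °C) gives the two C3 alcohols; the cis allylic alcohol F3 is separated by chromatography.
  - Epoxidation of F3 with VO(acac)2 and t-BuOOH (1.1 equiv) delivers oxygen syn to the ring hydroxyl and so syn to the side chain, giving the epoxy alcohol F4.
  - Dess–Martin periodinane then oxidises the secondary alcohol of F4 to give 8.

Further compounds
F1 | step 1 | racemic α-ionone | CC(=O)/C=C/C1C(C)(C)CCC=C1C
F2 | step 3 | (S)-vinyl-α-ionol = (1E)-3-methyl-1-[(1S)-2,6,6-trimethylcyclohex-2-en-1-yl]penta-1,4-dien-3-ol (both epimers at the carbinol carbon) | C=CC(C)(O)/C=C/[C@H]1C(C)(C)CCC=C1C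
F3 | step 6 | cis allylic alcohol = (1R,4S)-4-[(1E)-3-hydroxy-3-methylpenta-1,4-dien-1-yl]-3,5,5-trimethylcyclohex-2-en-1-ol (ring OH cis to side chain) | C=CC(C)(O)/C=C/[C@H]1C(C)(C)C[C@@H](O)C=C1C
F4 | step 6 | epoxy alcohol = 5-[(1E)-3-hydroxy-3-methylpenta-1,4-dien-1-yl]-4,4,6-trimethyl-7-oxabicyclo[4.1.0]heptan-2-ol with ring OH, epoxide oxygen and side chain all cis | C=CC(C)(O)/C=C/[C@H]1C(C)(C)C[C@@H](O)[C@@H]2[C@@]1(C)O2
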